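Per mole of G or D converted we take one mole of X spent, and that unit reduces the question to two amounts: the X charged and the X spent by the moment we look.

| flask | G | D | X | E | remark |
|---|---|---|---|---|---|
| grey | 0.43 M | 0.43 M | 1.28 M | 64 mM | run made earlier |
| ochre | 0.96 M | 0.96 M | 1.28 M | 64 mM | run made earlier |
| flask | 0.64 M | 0.64 M | 1.28 M | 64 mM |  |

| run | time / min | J / % |
|---|---|---|
| grey | 0.667 | 35.0 |
| grey | 2.00 | 42.6 |
| grey | 3.00 | 43.8 |
| grey | 5.00 | 44.6 |
| ochre | 0.667 | 31.0 |
| ochre | 2.00 | 37.4 |
| ochre | 3.00 | 38.4 |
| ochre | 5.00 | 38.2 |

(each reading ± 0.3 percentage points)

- apparent order in X when 30% of the G and D together are converted (percent change of the rate of making J for one percent more X charged)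
- factor on the rate of making J when 30% of the G and D together are converted if X is charged twice over

- E is single-handed; G and D are mirror images of each other, charged as a racemate, each of them at the stated concentration
- no earlier run changes the charge of X; that part of a forecast is a guess

In this flask, G and D together match the X charge, so at 30% conversion X has given up 30.0% of its charge. At fixed conversion the fractions of substrate stay about level, and the amount of X spent stays the same when more is charged. So we define the lever as the X charged over the X present at that conversion, 1.43: one percent more charge means that many percent more X present.

J levels off below 50% in both runs, which we read as a dying catalyst. Our own reckoning guesses a rate of first order in the X present, since no run tests it, and gives an apparent order of the lever plus a correction for catalyst that has had less time to die. Doubling the charge multiplies the X present by 2.43. The forecast differs, at 0.3 and 1.25, and counts a gain from the “catalyst surviving longer at fixed conversion”.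

The flask gives an order of 1.9 and a factor of 2.95.

    X + E + G → E + J (k = 0.622 L² mol⁻² s⁻¹)
    X + E + D → E + Z (k = 0.0944 L² mol⁻² s⁻¹)
    E → L (k = 0.0170 s⁻¹)

Taking the lever from that order leaves 0.476, and this flask reaches the conversion at 0.322 min, which is 0.328 of the lifetime of E. The ochre run had passed that conversion by its J reading of 31.0% at 0.667 min, and in ochre 30% conversion takes 45.0% of the X charge, a lever of 1.82.

(Readings and results are calculated from invented constants.)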